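**Retrosynthetic overview**
1. Theasinensin C is the C2'–C2' (ring B to ring B) dimer of (−)-epigallocatechin, so the only disconnection is the biaryl bond; all four stereocentres and all permanent rings are bought in the monomer.
2. The biaryl bond is traced back to a [3,3]-sigmatropic (Claisen-type) shift within the hemiketal that two ring-B o-quinones form with each other.
3. The shift gives the quinone-level dimer dehydrotheasinensin C, with an sp3 methine at the future axis; reduction and enolisation turn that centre into the (R)-axis.
4. Ring order: no permanent ring is built; a dihydrobenzofuran hemiketal ring closes after the C–C bond (step 1) and is opened again in the reduction (step 2).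

Assumption: theasinensin C is the (R)-biaryl atropisomer (the SMILES does not encode the axis; the S-atropisomer is theasinensin E), and (−)-epigallocatechin, a catalogue green-tea catechin, is the commercial chiral starting material.

Step 1
Reactants: 1 (−)-epigallocatechin (two molecules)
Product: 5 dehydrotheasinensin C hydrate, via o-quinone 2 (not isolated), via quinone hemiketal 3 (not isolated), via ene-trione dimer 4 (not isolated)
Conditions: CuCl2·2H2O (2.2 equiv per 1), H2O, rt, 12 h; filter; Diaion HP-20 (H2O, then 40 % aq. MeOH); freeze-dry
Reagents that add atoms: water, O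
Why: Divalent copper oxidises only the pyrogallol ring B to hydroxy-o-quinone 2, two molecules of which join through hemiketal 3 and a [3,3]-sigmatropic (Claisen-type) shift that forges the C2'–C2' bond on the face fixed by the two stacked (2R,3R)-chromans (substrate control of the new methine), after which the regenerated phenol closes the cis-fused hemiketal (the only unstrained fusion, so the hemiketal carbon follows the methine) and water hydrates C4'.

Course of step 1:
- Oxidation: 1 gives 2 (two electrons and two protons per molecule).
- Hemiketal: the enolic 3'-OH of one molecule of 2 adds to the C4' carbonyl of a second, giving 3, an allyl vinyl ether (C2'=C3'–O–C4'–C3'=C2').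
- [3,3] shift: the O–C4' bond breaks as the C2'–C2' bond forms, and the accepting ring enolises at once to the pyrogallol, giving 4. A direct conjugate addition of the enol to the second quinone would give the same bond and the same 4.
- Ring closure and hydration: the aromatic 3'-OH adds to the C3' carbonyl of the ene-trione and water adds to C4', giving 5, which is stable at the acidic pH set by the released HCl.
- Removing the copper chlorides here keeps them out of the hot reduction, where they would consume ascorbic acid and re-oxidise the product.

Step 2
Reactants: 5 dehydrotheasinensin C hydrate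
Product: 6 theasinensin C
Conditions: L-ascorbic acid (10 equiv), H2O, argon, 85 °C, 15 min; Sephadex LH-20 (EtOH, then aq. acetone)
Reagents that add atoms: none
Why: Ascorbic acid delivers two electrons and two protons to the 1,2-dicarbonyl unit of 5 (C4' hydrate in equilibrium with the ketone) faster than 5 dismutates, the hemiketal then opens and the methine enolises to the second pyrogallol ring, so its configuration passes to the hindered biaryl bond as the (R)-axis (centre-to-axis chirality transfer) while the four chroman stereocentres stay untouched at about pH 3.

**Compound list**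
1 | (−)-epigallocatechin, (2R,3R)-2-(3,4,5-trihydroxyphenyl)chroman-3,5,7-triol | Oc1cc(O)c2c(c1)O[C@H](c1cc(O)c(O)c(O)c1)[C@H](O)C2 | starting material
2 | epigallocatechin o-quinone, 3-hydroxy-5-[(2R,3R)-3,5,7-trihydroxychroman-2-yl]cyclohexa-3,5-diene-1,2-dione | Oc1cc(O)c2c(c1)O[C@H](C1=CC(=O)C(=O)C(O)=C1)[C@H](O)C2 | intermediate
3 | quinone hemiketal: enol oxygen (3'-O) of one quinone bonded to C4' of the other, whose ring is a 5,6-dihydroxy-6-(enyloxy)cyclohexa-2,4-dienone; both chromans (2R,3R); the hemiketal carbon is labile and left unspecified (it is destroyed in the shift) | Oc1cc(O)c2c(c1)O[C@H](C3=CC(=O)C(O)(OC4=CC(=CC(=O)C4=O)[C@H]5Oc6cc(O)cc(O)c6C[C@H]5O)C(O)=C3)[C@H](O)C2 | intermediate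
4 | ene-trione dimer: one ring B is again an aromatic pyrogallol; its C2' is bonded to the sp3 C2'–H of the other ring B, a cyclohex-5-ene-1,2,3-trione; methine configuration as drawn (the one that correlates with the R axis); both chromans (2R,3R) | Oc1cc(O)c2c(c1)O[C@H](c3cc(O)c(O)c(O)c3[C@H]4C(=O)C(=O)C(=O)C=C4[C@H]5Oc6cc(O)cc(O)c6C[C@H]5O)[C@H](O)C2 | intermediate
5 | dehydrotheasinensin C hydrate: aromatic 3'-O bonded to C3' of the oxidised ring (hemiketal OH), C4' gem-diol, C5' ketone, C6'=C1' enone, C2' methine H cis to the hemiketal OH (cis-fused dihydrobenzofuran); both chromans (2R,3R) | Oc1cc(O)c2c(c1)O[C@H](c3cc(O)c(O)c4O[C@@]5(O)C(O)(O)C(=O)C=C([C@H]6Oc7cc(O)cc(O)c7C[C@H]6O)[C@H]5c34)[C@H](O)C2 | intermediate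
6 | theasinensin C, 2',2'-linked bis[(2R,3R)-epigallocatechin], (R)-biaryl axis | Oc1cc(O)c2c(c1)O[C@H](c1cc(O)c(O)c(O)c1-c1c([C@H]3Oc4cc(O)cc(O)c4C[C@H]3O)cc(O)c(O)c1O)[C@H](O)C2 | target

**Total step count:** 2. **Longest linear sequence:** 2.

**Most likely points of failure**
The route has two steps; step 1 is entered twice because its C–C bond formation and its oxidation/isolation can fail independently.

1. Step 1, the C–C bond-forming event (3 to 4). Two free quinones may divert to benzotropolone-type or oligomeric products before they pair. The fallback couples a quinone with an unoxidised phenol instead of two quinones, which bypasses 5 and needs no reduction.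
   - It sets out from 1: o-chloranil (0.5 equiv) in acetone/THF at −40 °C turns half of 1 into 2 in the presence of the other half.
   - The ring-B 3'-OH of intact 1 adds to the C4' carbonyl of 2 to give the quinone–phenol hemiketal F1.
   - Its [3,3] shift, followed by tautomerisation of both rings, gives the biaryl directly at the theasinensin oxidation level.
   - The axis is then not set through a methine, so the atropisomer ratio is taken as found and the (R)-isomer is separated on Sephadex LH-20 after an aqueous ascorbic acid wash.
   - The sequence comes back to the route at 6.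

2. Step 2, the reduction and aromatisation of 5 at 85 °C. Dismutation of 5 (which also gives the S-atropisomer), C-2 epimerisation on heating, or air oxidation of the free polyphenol can erode yield and purity. The fallback isolates the product as a stable derivative.
   - It sets out from 5: Zn dust, Ac2O and pyridine at 0 °C to rt (reductive acetylation) give theasinensin C dodeca-O-acetate F2.
   - This is stable to air and silica gel, so any atropisomer or epimer is removed by chromatography.
   - K2CO3 in degassed MeOH at 0 °C under argon, then Amberlite IR-120 (H+ form), removes the acetates and the sequence comes back at 6.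

3. Step 1, oxidation of the galloyl-free substrate and isolation of labile 5. Without galloyl groups the two quinones stack less well, so other quinone dimers may compete, and 5 may not survive desalting. The fallback uses the galloyl esters as a removable template.
   - It sets out where the route does, but with bought (−)-epigallocatechin 3-O-gallate F3 in the place of 1.
   - CuCl2·2H2O in water at rt gives dehydrotheasinensin A hydrate F4 by the same hemiketal/[3,3] sequence, here favoured by stacking of the galloyl rings.
   - L-ascorbic acid at 85 °C reduces it to theasinensin A F5; this pair of operations is well precedented for the gallate (about 50 %).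
   - Tannase in water at pH 5 and 37 °C under argon then cleaves the two galloyl esters. It acts only on the achiral esters and sets no stereocentre.
   - The sequence comes back to the route at 6.

**Further compounds**
F1 | step 1 | quinone–phenol hemiketal (3'-O of intact epigallocatechin on C4' of quinone 2; hemiketal carbon labile, unspecified) | Oc1cc(O)c2c(c1)O[C@H](C3=CC(=O)C(O)(Oc4cc(cc(O)c4O)[C@H]5Oc6cc(O)cc(O)c6C[C@H]5O)C(O)=C3)[C@H](O)C2
F2 | step 2 | theasinensin C dodeca-O-acetate | CC(=O)Oc1cc(OC(C)=O)c2c(c1)O[C@H](c1cc(OC(C)=O)c(OC(C)=O)c(OC(C)=O)c1-c1c([C@H]3Oc4cc(OC(C)=O)cc(OC(C)=O)c4C[C@H]3OC(C)=O)cc(OC(C)=O)c(OC(C)=O)c1OC(C)=O)[C@H](OC(C)=O)C2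
F3 | step 1 | (−)-epigallocatechin 3-O-gallate | Oc1cc(O)c2c(c1)O[C@H](c1cc(O)c(O)c(O)c1)[C@H](OC(=O)c1cc(O)c(O)c(O)c1)C2
F4 | step 1 | dehydrotheasinensin A hydrate (3,3'-di-O-gallate of 5) | Oc1cc(O)c2c(c1)O[C@H](c3cc(O)c(O)c4O[C@@]5(O)C(O)(O)C(=O)C=C([C@H]6Oc7cc(O)cc(O)c7C[C@H]6OC(=O)c6cc(O)c(O)c(O)c6)[C@H]5c34)[C@H](OC(=O)c1cc(O)c(O)c(O)c1)C2
F5 | step 1 | theasinensin A (3,3'-di-O-gallate of 6, (R)-axis) | Oc1cc(O)c2c(c1)O[C@H](c1cc(O)c(O)c(O)c1-c1c([C@H]3Oc4cc(O)cc(O)c4C[C@H]3OC(=O)c3cc(O)c(O)c(O)c3)cc(O)c(O)c1O)[C@H](OC(=O)c1cc(O)c(O)c(O)c1)C2
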